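**Plan**

- Retrosynthesis: ring C is opened at O1–C2, and C2 is removed from C3 as a one-carbon insertion into a C3–boron bond. The resulting (R)-1,2-diarylethyl boronate is cut at C3–C1' and C4–C4a in one operation into a ring B chromenyllithium, vinylboronic ester and a ring A aryl triflate.
- Enabling feature: C3–C4 is a two-carbon bridge with ring B (C1') on C3 and ring A (C4a) on C4, which is a vinyl group arylated at both ends with boron left on C3. C2 sits one carbon beyond that boron.
- Ring A triflate (8 steps from 2,4,6-trihydroxybenzaldehyde): stepwise O-differentiation, ortho-Claisen for the C6 side chain, Dakin oxidation, triflation. The side chain is carried as allyl through the peracid step, which a prenyl alkene would not survive, and is made prenyl by cross metathesis.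
- Ring B bromide (3 steps from 4-bromoresorcinol): silylation, propargylation and Claisen cyclisation, so the chromene ring (ring D) arises first. The three components are then joined, C2 is inserted and oxidised, ring C is closed last by Mitsunobu etherification, and the silyl ethers are removed.
- Stereochemistry: the only stereocenter, C3 (R), is set by the chiral bisphosphine–palladium catalyst in the coupling and is carried through the stereoretentive Matteson homologation. No later step touches it.

Key step: step 12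

Assumption: the ligand enantiomer that delivers the R boronate is taken to be (Sp,Sp); both enantiomers are commercial, so the mirror-image ligand would be used if a model coupling pointed the other way.

**Route**

Step 1
Reactants: 1 2,4,6-trihydroxybenzaldehyde
Product: 2 2,6-dihydroxy-4-[(triisopropylsilyl)oxy]benzaldehyde
Conditions: TIPSCl (1.0 equiv), imidazole, DMF, −20 °C → 0 °C
Reagents that add atoms: triisopropylsilyl chloride, CC(C)[Si](Cl)(C(C)C)C(C)C
Why: Silyl ether formation under kinetic control, in which the 4-hydroxyl (para to the formyl group, most acidic, not chelated to the carbonyl) should take the single equivalent of the bulky silyl chloride.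

Step 2
Reactants: 2 2,6-dihydroxy-4-[(triisopropylsilyl)oxy]benzaldehyde
Product: 3 2-hydroxy-6-(methoxymethoxy)-4-[(triisopropylsilyl)oxy]benzaldehyde
Conditions: MOMCl (1.1 equiv), i-Pr2NEt, CH2Cl2, 0 °C
Reagents that add atoms: chloromethyl methyl ether, COCCl
Why: O-alkylation to the methoxymethyl acetal, where the two hydroxyls are equivalent and the one left after the first alkylation is locked in the hydrogen bond to the aldehyde, so the reaction should stop at the mono-ether.

Step 3
Reactants: 3 2-hydroxy-6-(methoxymethoxy)-4-[(triisopropylsilyl)oxy]benzaldehyde; 4 allyl bromide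
Product: 5 2-(allyloxy)-6-(methoxymethoxy)-4-[(triisopropylsilyl)oxy]benzaldehyde
Conditions: K2CO3, acetone, 55 °C
Reagents that add atoms: none
Why: Williamson ether synthesis on the chelated phenol, run in acetone so that carbonate does not attack the aryl silyl ether.

Step 4
Reactants: 5 2-(allyloxy)-6-(methoxymethoxy)-4-[(triisopropylsilyl)oxy]benzaldehyde
Product: 6 3-allyl-2-hydroxy-6-(methoxymethoxy)-4-[(triisopropylsilyl)oxy]benzaldehyde
Conditions: PhNEt2, 190 °C, argon
Reagents that add atoms: none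
Why: Aromatic Claisen rearrangement, in which the only open ortho position of the allyl ether is C3 (the other carries the formyl group), so the side chain is placed between the future C5 and C7 oxygens.

Step 5
Reactants: 6 3-allyl-2-hydroxy-6-(methoxymethoxy)-4-[(triisopropylsilyl)oxy]benzaldehyde
Product: 7 3-allyl-2-methoxy-6-(methoxymethoxy)-4-[(triisopropylsilyl)oxy]benzaldehyde
Conditions: MeI, K2CO3, acetone, 55 °C (sealed)
Reagents that add atoms: iodomethane, CI
Why: Williamson O-methylation of the phenol freed by the rearrangement, which fixes the C5 methoxy group.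

Step 6
Reactants: 7 3-allyl-2-methoxy-6-(methoxymethoxy)-4-[(triisopropylsilyl)oxy]benzaldehyde
Product: 9 3-allyl-2-methoxy-6-(methoxymethoxy)-4-[(triisopropylsilyl)oxy]phenol, via aryl formate 8 (not isolated)
Conditions: mCPBA (1.2 equiv), CH2Cl2, 0 °C; aq Na2S2O3 wash; then Et3N (cat.), MeOH, 0 °C
Reagents that add atoms: m-chloroperoxybenzoic acid, OOC(=O)c1cccc(Cl)c1
Why: Dakin oxidation (Baeyer–Villiger reaction of an aryl aldehyde), in which the electron-rich aryl group migrates to give the formate, the monosubstituted allyl alkene is epoxidised far more slowly than the aldehyde is oxidised, and the formate is cleaved by mild methanolysis once excess peracid is destroyed.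

Step 7
Reactants: 9 3-allyl-2-methoxy-6-(methoxymethoxy)-4-[(triisopropylsilyl)oxy]phenol
Product: 10 3-allyl-2-methoxy-6-(methoxymethoxy)-4-[(triisopropylsilyl)oxy]phenyl trifluoromethanesulfonate
Conditions: Tf2O, pyridine, CH2Cl2, −20 °C → 0 °C
Reagents that add atoms: trifluoromethanesulfonic anhydride, O=S(=O)(OS(=O)(=O)C(F)(F)F)C(F)(F)F
Why: O-sulfonylation of the phenol, with pyridine at low temperature keeping the methoxymethyl acetal and the silyl ether intact.

Step 8
Reactants: 10 3-allyl-2-methoxy-6-(methoxymethoxy)-4-[(triisopropylsilyl)oxy]phenyl trifluoromethanesulfonate; 11 2-methyl-2-butene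
Product: 12 2-methoxy-6-(methoxymethoxy)-3-(3-methylbut-2-en-1-yl)-4-[(triisopropylsilyl)oxy]phenyl trifluoromethanesulfonate
Conditions: second-generation Grubbs catalyst RuCl2(=CHPh)(PCy3)(H2IMes) (5 mol%), 2-methyl-2-butene/CH2Cl2, 40 °C
Reagents that add atoms: none
Why: Olefin cross metathesis of a terminal alkene with excess 2-methyl-2-butene, a standard allyl-to-prenyl conversion to which the aryl triflate and the ethers are inert.

Step 9
Reactants: 13 4-bromoresorcinol
Product: 14 2-bromo-5-[(triisopropylsilyl)oxy]phenol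
Conditions: TIPSCl (1.0 equiv), imidazole, CH2Cl2, 0 °C
Reagents that add atoms: triisopropylsilyl chloride, CC(C)[Si](Cl)(C(C)C)C(C)C
Why: Selective silylation, in which the hydroxyl para to bromine is unhindered while the one ortho to bromine is shielded, so the bulky silyl chloride should take the former (the future O4').

Step 10
Reactants: 14 2-bromo-5-[(triisopropylsilyl)oxy]phenol; 15 3-chloro-3-methylbut-1-yne
Product: 16 1-bromo-2-[(2-methylbut-3-yn-2-yl)oxy]-4-[(triisopropylsilyl)oxy]benzene
Conditions: DBU, CuCl2 (1 mol%), MeCN, 0 °C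
Reagents that add atoms: none
Why: Copper-catalysed O-alkylation of a phenol with a tertiary propargylic chloride, a method that tolerates ortho-substituted phenols and avoids elimination of the chloride.

Step 11
Reactants: 16 1-bromo-2-[(2-methylbut-3-yn-2-yl)oxy]-4-[(triisopropylsilyl)oxy]benzene
Product: 17 8-bromo-2,2-dimethyl-5-[(triisopropylsilyl)oxy]-2H-chromene
Conditions: PhNEt2, 185 °C, argon
Reagents that add atoms: none
Why: Propargyl Claisen rearrangement followed by 1,5-hydrogen shift and 6π oxa-electrocyclisation builds the 2,2-dimethylchromene, and because bromine blocks the other ortho position the ring can only close at the carbon between the two oxygens.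

Step 12
Reactants: 17 8-bromo-2,2-dimethyl-5-[(triisopropylsilyl)oxy]-2H-chromene; 18 vinylboronic acid pinacol ester; 12 2-methoxy-6-(methoxymethoxy)-3-(3-methylbut-2-en-1-yl)-4-[(triisopropylsilyl)oxy]phenyl trifluoromethanesulfonate
Product: 21 2-[(1R)-1-{2,2-dimethyl-5-[(triisopropylsilyl)oxy]-2H-chromen-8-yl}-2-{2-methoxy-6-(methoxymethoxy)-3-(3-methylbut-2-en-1-yl)-4-[(triisopropylsilyl)oxy]phenyl}ethyl]-4,4,5,5-tetramethyl-1,3,2-dioxaborolane, via chromenyllithium 19 (not isolated), via lithium vinylborate complex 20 (not isolated)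
Conditions: 17, n-BuLi (1.0 equiv), THF, −78 °C; 18, −78 °C → rt; volatiles removed in vacuo, fresh THF; 12 (0.75 equiv), Pd(OAc)2 (3 mol%), (Sp,Sp)-1,1'-bis[bis(4-methoxy-3,5-dimethylphenyl)phosphino]-2,2'-bis[(R)-α-(dimethylamino)benzyl]ferrocene (MandyPhos-type ligand, 3.6 mol%), 60 °C
Reagents that add atoms: none
Why: Oxidative addition of triflate 12 to zerovalent palladium gives a cationic arylpalladium that binds the boron-bound vinyl group of 20; the chromenyl group then shifts from boron to the internal carbon anti to palladium (1,2-metallate shift) while palladium bonds the terminal carbon, and reductive elimination forms C4–C4a, so C3–C1' and C4–C4a are made in one catalytic cycle. The closest known reaction is the palladium-catalysed enantioselective conjunctive cross-coupling of vinylboron ate complexes with aryl triflates. No ring is closed. The single new stereocenter, C3, is controlled by the chiral ferrocenyl bisphosphine, which selects the alkene face that palladium occupies during the shift, and the R configuration is the one required. The step needs the conjunctive path to outrun direct Suzuki-type transfer of the chromenyl or vinyl group and needs the prenyl and chromene alkenes to stay out of the cycle: the triflate keeps palladium cationic for alkene binding, halide ion is avoided by making 19 with n-BuLi and stripping 1-bromobutane before the catalyst is added, and only the boron-bound alkene can undergo the metallate shift. The methoxymethyl ether was chosen as the small group next to the triflate so that oxidative addition at the di-ortho-oxygenated carbon is hindered as little as possible.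

Step 13
Reactants: 21 2-[(1R)-1-{2,2-dimethyl-5-[(triisopropylsilyl)oxy]-2H-chromen-8-yl}-2-{2-methoxy-6-(methoxymethoxy)-3-(3-methylbut-2-en-1-yl)-4-[(triisopropylsilyl)oxy]phenyl}ethyl]-4,4,5,5-tetramethyl-1,3,2-dioxaborolane
Product: 24 (2R)-2-{2,2-dimethyl-5-[(triisopropylsilyl)oxy]-2H-chromen-8-yl}-3-{2-methoxy-6-(methoxymethoxy)-3-(3-methylbut-2-en-1-yl)-4-[(triisopropylsilyl)oxy]phenyl}propan-1-ol, via chloromethyl borate complex 22 (not isolated), via homologated pinacol boronate 23 (not isolated)
Conditions: BrCH2Cl (3 equiv), n-BuLi (2.5 equiv), THF, −78 °C → rt; then NaBO3·4H2O, THF/H2O, rt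
Reagents that add atoms: bromochloromethane, ClCBr; sodium perborate tetrahydrate, [Na+].[O-]OB=O.O.O.O.O
Why: Matteson homologation, in which chloromethyllithium generated in the presence of 21 adds to boron, the benzylic carbon migrates with retention of configuration and expels chloride, and perborate oxidation of the new primary C–B bond gives the C2 alcohol with C3 still R.

Step 14
Reactants: 24 (2R)-2-{2,2-dimethyl-5-[(triisopropylsilyl)oxy]-2H-chromen-8-yl}-3-{2-methoxy-6-(methoxymethoxy)-3-(3-methylbut-2-en-1-yl)-4-[(triisopropylsilyl)oxy]phenyl}propan-1-ol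
Product: 25 2-[(2R)-2-{2,2-dimethyl-5-[(triisopropylsilyl)oxy]-2H-chromen-8-yl}-3-hydroxypropyl]-3-methoxy-4-(3-methylbut-2-en-1-yl)-5-[(triisopropylsilyl)oxy]phenol
Conditions: ZnBr2 (1.5 equiv), n-PrSH (3 equiv), CH2Cl2, 0 °C, short reaction time
Reagents that add atoms: none
Why: Lewis-acid-assisted acetal cleavage in which the thiol traps the methoxymethyl cation, conditions that act within minutes at 0 °C and should leave aryl silyl ethers, the alcohol and both alkenes alone.

Step 15
Reactants: 25 2-[(2R)-2-{2,2-dimethyl-5-[(triisopropylsilyl)oxy]-2H-chromen-8-yl}-3-hydroxypropyl]-3-methoxy-4-(3-methylbut-2-en-1-yl)-5-[(triisopropylsilyl)oxy]phenol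
Product: 26 (3R)-3-{2,2-dimethyl-5-[(triisopropylsilyl)oxy]-2H-chromen-8-yl}-5-methoxy-6-(3-methylbut-2-en-1-yl)-7-[(triisopropylsilyl)oxy]chromane
Conditions: PPh3, DIAD, THF, 0 °C → rt
Reagents that add atoms: none
Why: Intramolecular Mitsunobu etherification (6-exo-tet), in which the only free phenol, O1–H, displaces the activated primary oxygen at C2 while C3 is not involved and keeps its configuration.

Step 16
Reactants: 26 (3R)-3-{2,2-dimethyl-5-[(triisopropylsilyl)oxy]-2H-chromen-8-yl}-5-methoxy-6-(3-methylbut-2-en-1-yl)-7-[(triisopropylsilyl)oxy]chromane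
Product: 27 (3R)-3-(5-hydroxy-2,2-dimethyl-2H-chromen-8-yl)-5-methoxy-6-(3-methylbut-2-en-1-yl)chroman-7-ol
Conditions: TBAF (2.5 equiv), AcOH (2.5 equiv), THF, 0 °C, argon
Reagents that add atoms: none
Why: Fluoride-induced cleavage of both aryl silyl ethers, buffered with acetic acid so that the liberated phenols are not oxidised and the prenyl group next to the new C7 hydroxyl and the chromene see no strong acid.

**Compound list**

1 | 2,4,6-trihydroxybenzaldehyde | O=Cc1c(O)cc(O)cc1O | starting material
2 | 2,6-dihydroxy-4-[(triisopropylsilyl)oxy]benzaldehyde | O=Cc1c(O)cc(O[Si](C(C)C)(C(C)C)C(C)C)cc1O | intermediate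
3 | 2-hydroxy-6-(methoxymethoxy)-4-[(triisopropylsilyl)oxy]benzaldehyde | O=Cc1c(O)cc(O[Si](C(C)C)(C(C)C)C(C)C)cc1OCOC | intermediate
4 | allyl bromide | C=CCBr | starting material
5 | 2-(allyloxy)-6-(methoxymethoxy)-4-[(triisopropylsilyl)oxy]benzaldehyde | O=Cc1c(OCC=C)cc(O[Si](C(C)C)(C(C)C)C(C)C)cc1OCOC | intermediate
6 | 3-allyl-2-hydroxy-6-(methoxymethoxy)-4-[(triisopropylsilyl)oxy]benzaldehyde | O=Cc1c(O)c(CC=C)c(O[Si](C(C)C)(C(C)C)C(C)C)cc1OCOC | intermediate
7 | 3-allyl-2-methoxy-6-(methoxymethoxy)-4-[(triisopropylsilyl)oxy]benzaldehyde | O=Cc1c(OC)c(CC=C)c(O[Si](C(C)C)(C(C)C)C(C)C)cc1OCOC | intermediate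
8 | 3-allyl-2-methoxy-6-(methoxymethoxy)-4-[(triisopropylsilyl)oxy]phenyl formate | O=COc1c(OC)c(CC=C)c(O[Si](C(C)C)(C(C)C)C(C)C)cc1OCOC | intermediate
9 | 3-allyl-2-methoxy-6-(methoxymethoxy)-4-[(triisopropylsilyl)oxy]phenol | Oc1c(OC)c(CC=C)c(O[Si](C(C)C)(C(C)C)C(C)C)cc1OCOC | intermediate
10 | 3-allyl-2-methoxy-6-(methoxymethoxy)-4-[(triisopropylsilyl)oxy]phenyl trifluoromethanesulfonate | COc1c(CC=C)c(O[Si](C(C)C)(C(C)C)C(C)C)cc(OCOC)c1OS(=O)(=O)C(F)(F)F | intermediate
11 | 2-methyl-2-butene | CC=C(C)C | starting material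
12 | 2-methoxy-6-(methoxymethoxy)-3-(3-methylbut-2-en-1-yl)-4-[(triisopropylsilyl)oxy]phenyl trifluoromethanesulfonate | COc1c(CC=C(C)C)c(O[Si](C(C)C)(C(C)C)C(C)C)cc(OCOC)c1OS(=O)(=O)C(F)(F)F | intermediate
13 | 4-bromoresorcinol | Oc1ccc(Br)c(O)c1 | starting material
14 | 2-bromo-5-[(triisopropylsilyl)oxy]phenol | Oc1cc(O[Si](C(C)C)(C(C)C)C(C)C)ccc1Br | intermediate
15 | 3-chloro-3-methylbut-1-yne | C#CC(C)(C)Cl | starting material
16 | 1-bromo-2-[(2-methylbut-3-yn-2-yl)oxy]-4-[(triisopropylsilyl)oxy]benzene | C#CC(C)(C)Oc1cc(O[Si](C(C)C)(C(C)C)C(C)C)ccc1Br | intermediate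
17 | 8-bromo-2,2-dimethyl-5-[(triisopropylsilyl)oxy]-2H-chromene | Brc1ccc(O[Si](C(C)C)(C(C)C)C(C)C)c2c1OC(C)(C)C=C2 | intermediate
18 | vinylboronic acid pinacol ester (4,4,5,5-tetramethyl-2-vinyl-1,3,2-dioxaborolane) | C=CB1OC(C)(C)C(C)(C)O1 | starting material
19 | {2,2-dimethyl-5-[(triisopropylsilyl)oxy]-2H-chromen-8-yl}lithium | [Li]c1ccc(O[Si](C(C)C)(C(C)C)C(C)C)c2c1OC(C)(C)C=C2 | intermediate
20 | lithium {2,2-dimethyl-5-[(triisopropylsilyl)oxy]-2H-chromen-8-yl}(pinacolato)(vinyl)borate | [Li+].C=C[B-]1(OC(C)(C)C(C)(C)O1)c1ccc(O[Si](C(C)C)(C(C)C)C(C)C)c2c1OC(C)(C)C=C2 | intermediate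
21 | 2-[(1R)-1-{2,2-dimethyl-5-[(triisopropylsilyl)oxy]-2H-chromen-8-yl}-2-{2-methoxy-6-(methoxymethoxy)-3-(3-methylbut-2-en-1-yl)-4-[(triisopropylsilyl)oxy]phenyl}ethyl]-4,4,5,5-tetramethyl-1,3,2-dioxaborolane | COc1c(CC=C(C)C)c(O[Si](C(C)C)(C(C)C)C(C)C)cc(OCOC)c1C[C@H](c1ccc(O[Si](C(C)C)(C(C)C)C(C)C)c2c1OC(C)(C)C=C2)B1OC(C)(C)C(C)(C)O1 | intermediate
22 | lithium (chloromethyl)borate complex of 21 (chloromethyl group on boron, C3 still R) | [Li+].COc1c(CC=C(C)C)c(O[Si](C(C)C)(C(C)C)C(C)C)cc(OCOC)c1C[C@H](c1ccc(O[Si](C(C)C)(C(C)C)C(C)C)c2c1OC(C)(C)C=C2)[B-]1(CCl)OC(C)(C)C(C)(C)O1 | intermediate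
23 | 2-[(2R)-2-{2,2-dimethyl-5-[(triisopropylsilyl)oxy]-2H-chromen-8-yl}-3-{2-methoxy-6-(methoxymethoxy)-3-(3-methylbut-2-en-1-yl)-4-[(triisopropylsilyl)oxy]phenyl}propyl]-4,4,5,5-tetramethyl-1,3,2-dioxaborolane | COc1c(CC=C(C)C)c(O[Si](C(C)C)(C(C)C)C(C)C)cc(OCOC)c1C[C@H](c1ccc(O[Si](C(C)C)(C(C)C)C(C)C)c2c1OC(C)(C)C=C2)CB1OC(C)(C)C(C)(C)O1 | intermediate
24 | (2R)-2-{2,2-dimethyl-5-[(triisopropylsilyl)oxy]-2H-chromen-8-yl}-3-{2-methoxy-6-(methoxymethoxy)-3-(3-methylbut-2-en-1-yl)-4-[(triisopropylsilyl)oxy]phenyl}propan-1-ol | COc1c(CC=C(C)C)c(O[Si](C(C)C)(C(C)C)C(C)C)cc(OCOC)c1C[C@H](c1ccc(O[Si](C(C)C)(C(C)C)C(C)C)c2c1OC(C)(C)C=C2)CO | intermediate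
25 | 2-[(2R)-2-{2,2-dimethyl-5-[(triisopropylsilyl)oxy]-2H-chromen-8-yl}-3-hydroxypropyl]-3-methoxy-4-(3-methylbut-2-en-1-yl)-5-[(triisopropylsilyl)oxy]phenol | COc1c(CC=C(C)C)c(O[Si](C(C)C)(C(C)C)C(C)C)cc(O)c1C[C@H](c1ccc(O[Si](C(C)C)(C(C)C)C(C)C)c2c1OC(C)(C)C=C2)CO | intermediate
26 | (3R)-3-{2,2-dimethyl-5-[(triisopropylsilyl)oxy]-2H-chromen-8-yl}-5-methoxy-6-(3-methylbut-2-en-1-yl)-7-[(triisopropylsilyl)oxy]chromane | COc1c(CC=C(C)C)c(O[Si](C(C)C)(C(C)C)C(C)C)cc2c1C[C@H](c1ccc(O[Si](C(C)C)(C(C)C)C(C)C)c3c1OC(C)(C)C=C3)CO2 | intermediate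
27 | (3R)-3-(5-hydroxy-2,2-dimethyl-2H-chromen-8-yl)-5-methoxy-6-(3-methylbut-2-en-1-yl)chroman-7-ol (CNP0119857.1) | COc1c(CC=C(C)C)c(O)cc2c1C[C@H](c1ccc(O)c3c1OC(C)(C)C=C3)CO2 | target

**Step count and risks**

Total steps: 16. Longest linear sequence: 13 (steps 1–8, then 12–16); the ring B branch (steps 9–11) joins at step 12.

Steps most likely to fail:

1. Step 12. Oxidative addition of the di-ortho-oxygenated triflate to the chiral bisphosphine–palladium complex may be too slow, or direct transfer of the chromenyl group from boron to palladium may outrun the metallate shift; facial selectivity may also erode with the ortho-alkoxy migrating group. The fallback makes the C3–B stereocenter and the C4–C4a bond in separate, known steps. It sets out from bromide 17 and vinylboronate 18: Suzuki–Miyaura vinylation (Pd(OAc)2/SPhos, K3PO4, dioxane/H2O, 80 °C) should give the ring B styrene 2,2-dimethyl-5-[(triisopropylsilyl)oxy]-8-vinyl-2H-chromene F1. Enantioselective alkene diboration (B2(pin)2, Pt(dba)3 as zerovalent platinum source, TADDOL-derived phosphonite ligand of the enantiomer giving the R product) should give the vicinal bis(boronate) 2,2'-[(1R)-1-{2,2-dimethyl-5-[(triisopropylsilyl)oxy]-2H-chromen-8-yl}ethane-1,2-diyl]bis(4,4,5,5-tetramethyl-1,3,2-dioxaborolane) F2. Chemoselective Suzuki–Miyaura coupling of its primary C–B bond with triflate 12 (Pd(OAc)2/RuPhos, K3PO4, THF/H2O, 70 °C), where an achiral ligand suited to hindered electrophiles can be chosen freely, would come back to the route at boronate 21.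

2. Step 13. The crowded secondary boronate may capture the short-lived chloromethyllithium more slowly than the carbenoid decomposes, returning 21. The fallback inserts the carbon in two stages with a longer-lived carbenoid. It sets out from 21: preformed dichloromethyllithium (CH2Cl2, n-BuLi, THF, −100 °C) should give the lithium dichloromethyl borate complex F3, which on warming with ZnCl2 should rearrange to the α-chloro boronic ester F4 (a mixture at the CHCl carbon, of no consequence). KBH(Oi-Pr)3 should then add hydride to boron to give the potassium hydridoborate F5, and hydride migration with loss of chloride would come back to the route at homologated boronate 23, which is oxidised with perborate as in step 13.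

3. Step 14. Cleavage of the methoxymethyl ether may be accompanied by loss of the aryl silyl ethers or by Lewis-acid- or thiol-mediated addition to the prenyl and chromene alkenes, giving mixtures that the Mitsunobu reaction cannot use. The fallback does not liberate the phenol separately and closes ring C by phenoxide displacement instead. It sets out from alcohol 24: mesylation (MsCl, Et3N, CH2Cl2, 0 °C) should give the primary mesylate F6. TMSOTf/2,2'-bipyridyl (CH2Cl2, 0 °C), a non-protic exchange of the aryl acetal for a silyl group, should give the aryl trimethylsilyl ether mesylate F7. TBAF in THF would then remove all three silyl groups while the C8a phenoxide closes ring C on the mesylate (intramolecular Williamson etherification), coming back to the route at target 27.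

**Further compounds**

F1 | step 12 | 2,2-dimethyl-5-[(triisopropylsilyl)oxy]-8-vinyl-2H-chromene | C=Cc1ccc(O[Si](C(C)C)(C(C)C)C(C)C)c2c1OC(C)(C)C=C2
F2 | step 12 | 2,2'-[(1R)-1-{2,2-dimethyl-5-[(triisopropylsilyl)oxy]-2H-chromen-8-yl}ethane-1,2-diyl]bis(4,4,5,5-tetramethyl-1,3,2-dioxaborolane) | CC1(C)OB(OC1(C)C)C[C@H](c1ccc(O[Si](C(C)C)(C(C)C)C(C)C)c2c1OC(C)(C)C=C2)B1OC(C)(C)C(C)(C)O1
F3 | step 13 | lithium (dichloromethyl)borate complex of 21 (C3 configuration as in 21) | [Li+].COc1c(CC=C(C)C)c(O[Si](C(C)C)(C(C)C)C(C)C)cc(OCOC)c1C[C@H](c1ccc(O[Si](C(C)C)(C(C)C)C(C)C)c2c1OC(C)(C)C=C2)[B-]1(C(Cl)Cl)OC(C)(C)C(C)(C)O1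
F4 | step 13 | α-chloro boronic ester, 2-[1-chloro-2-{chromenyl}-3-{aryl}propyl]-4,4,5,5-tetramethyl-1,3,2-dioxaborolane (C3 configuration as in 21, CHCl carbon undefined) | COc1c(CC=C(C)C)c(O[Si](C(C)C)(C(C)C)C(C)C)cc(OCOC)c1C[C@H](c1ccc(O[Si](C(C)C)(C(C)C)C(C)C)c2c1OC(C)(C)C=C2)C(Cl)B1OC(C)(C)C(C)(C)O1
F5 | step 13 | potassium hydridoborate of the α-chloro boronic ester | [K+].COc1c(CC=C(C)C)c(O[Si](C(C)C)(C(C)C)C(C)C)cc(OCOC)c1C[C@H](c1ccc(O[Si](C(C)C)(C(C)C)C(C)C)c2c1OC(C)(C)C=C2)C(Cl)[BH-]1OC(C)(C)C(C)(C)O1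
F6 | step 14 | (2R)-2-{2,2-dimethyl-5-[(triisopropylsilyl)oxy]-2H-chromen-8-yl}-3-{2-methoxy-6-(methoxymethoxy)-3-(3-methylbut-2-en-1-yl)-4-[(triisopropylsilyl)oxy]phenyl}propyl methanesulfonate | COc1c(CC=C(C)C)c(O[Si](C(C)C)(C(C)C)C(C)C)cc(OCOC)c1C[C@H](c1ccc(O[Si](C(C)C)(C(C)C)C(C)C)c2c1OC(C)(C)C=C2)COS(C)(=O)=O
F7 | step 14 | (2R)-2-{2,2-dimethyl-5-[(triisopropylsilyl)oxy]-2H-chromen-8-yl}-3-{2-methoxy-3-(3-methylbut-2-en-1-yl)-4-[(triisopropylsilyl)oxy]-6-[(trimethylsilyl)oxy]phenyl}propyl methanesulfonate | COc1c(CC=C(C)C)c(O[Si](C(C)C)(C(C)C)C(C)C)cc(O[Si](C)(C)C)c1C[C@H](c1ccc(O[Si](C(C)C)(C(C)C)C(C)C)c2c1OC(C)(C)C=C2)COS(C)(=O)=O
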